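**Atom numbering used throughout:** ring C1 (stereocentre), C2, C3=C4(CO2H), C5, C6, C7=C8(CH3), C9, C10, C11=C12(CH3), C13, C14; C15 is the side-chain carbon on C1 that carries the exocyclic CH2.

## Structural features

The target is a C25 acid built on a 14-membered carbocycle (C1–C14) that carries a 6-methylhepta-1,5-dien-2-yl chain at C1 through C15. The ring holds three trisubstituted alkenes, each separated from the next by two methylene groups: C3=C4 with the carboxyl group on C4 (C2 and CO2H cis, CIP Z), C7=C8 with its methyl on C8 (E), and C11=C12 with its methyl on C12 (Z). C1 is the only stereocentre and is R. It is flanked by the ring methylenes C2 and C14 and by the sp2 carbon C15, so no neighbouring stereocentre can relay its configuration. In an open-chain precursor with two-carbon arms, C1 is stereogenic only as long as the two arms stay chemically different. The 1,1-disubstituted alkene at C15, the prenyl-type alkene of the side chain and the ring alkenes are sensitive to strong acid (cation–olefin and transannular reactions), to halogens and to hydroboration, and the conjugated acid can isomerise or deconjugate under strong base or light. The real difficulty is the control of three trisubstituted alkene geometries of different sense, together with a macrocyclic C–C bond formation that must not erode them. The key step exploits the C11=C12 unit of the ring: a Z alkene whose methyl sits on C12 and whose other two substituents are the sp3 carbons C13 and C10 is a propyne molecule to which C13 and C10 have been added on the same side.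

## Logic of the disconnections

35 ⇒ 34. Only the ester C–O bond is touched. The carboxyl group is carried as a methyl ester because the free acid would not survive the organometallic steps. The forward step must hydrolyse a conjugated ester without moving or isomerising C3=C4.

34 ⇒ 33 (from 32). The ring bond C4–C5 is cut. It is the only ring bond that joins an sp3 carbon to the carboxyl-bearing sp2 carbon, so the C3=C4 geometry can be fixed in an open chain and carried into the ring by a stereoretentive coupling. The macrocycle becomes an acyclic chain with all three alkenes in place. The forward step demands that zinc enters the C5–I bond and not the C4–I bond, and that cyclisation outruns oligomerisation.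

32 ⇒ 31 ⇒ 30. No C–C bond is cut; C5–I goes back to C5–OH and then to the silyl ether. A primary iodide cannot coexist with the base, tin hydride and palladium of the preceding steps, so it is introduced last. The desilylation must leave the iodoenoate untouched.

30 ⇒ 28 (through 29). The C4–I and C3–H bonds are removed to return the C3≡C4 triple bond. Syn addition of hydrogen and tin across an ynoate places C2 cis to the ester, which is the geometry the target needs. The forward step demands tin at C4 (α to the ester) and an iodination that proceeds with retention and spares the other alkenes.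

28 ⇒ 26 ⇒ 25 ⇒ 24. The C4–CO2Me bond is cut, then C4 itself is removed (it comes from a one-carbon diazophosphonate homologation of the C3 aldehyde), then the aldehyde is masked as an acetal. The chain now ends at C3 in a form that tolerates magnesium and copper reagents. The acetal must be hydrolysed without loss of the silyl ether; C1 is β to the aldehyde and cannot epimerise.

24 ⇒ 21 + 20 + 19 (key disconnection). The bonds C12–C13 and C10–C11 are cut. This removes the Z alkene as propyne and divides the chain into a chiral C13 nucleophile and an achiral C10 electrophile of similar size. The forward step must add C13 to the methyl-bearing carbon, add syn, and alkylate the alkenyl–copper bond with retention.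

21 ⇒ 10 ⇒ 9 ⇒ 8. C13–Mg goes back to C13–Br, C13–OH and the C13 ester. At every stage the two arms on C1 remain different (ester, alcohol or bromide against acetal), so C1 stays stereogenic. Compound 9 is a δ-hydroxy acetal and must be handled without acid.

8 ⇒ 7 + 4. The C1–C15 bond is cut. C1 is β to the C13 carbonyl, so the only stereocentre can be set by a chiral catalyst in a conjugate addition. A chiral fragment becomes an achiral enoate and an achiral alkenylboronate. The forward step demands facial selectivity on an acyclic enoate with a 1-substituted alkenyl group.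

7 ⇒ 5 + 6, and 4 ⇒ 2 ⇒ 1. The C14=C1 alkene of 7 is cut by cross-metathesis into two commercial alkenes, which delivers the five-carbon unit with the acetal already in place. The C15–B bond of 4 is traced to the carbonyl carbon of 1 through a hydrazone; deprotonation must occur at the methyl group.

19 ⇒ 18 ⇒ 17 ⇒ 16 ⇒ 12 + 13, and 12 ⇒ 11. After functional-group changes at C10 and C5, the C6–C7 bond and the C8–CH3 bond are cut. Syn addition of methyl and aluminium across the alkyne of 12 fixes the E geometry, and the alkenyl–aluminium bond opens 13 with retention. The two oxygens must carry different silyl groups so that only C10 is converted to the iodide.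

## Other disconnections considered

Alternative 1: The cut is the ring bond C1–C2, with C15=CH2 arising from an allylic C–O bond. In the forward step a chiral lithium amide would remove one enantiotopic propargylic proton at C2 of the 17-membered cyclic propargylic allylic ether A2. The carbanion would add to C1 in a [2,3]-Wittig shift to give the 14-membered propargylic alcohol A1, creating C1, the exocyclic methylene and the carbocycle in one event.
- In its favour: a 17-membered ether is closed by simple O-alkylation, the contraction is entropically easy, and the C2 hydroxyl could direct a trans-hydroalumination–iodination to C4. On ring formation and on events per step this plan is the better one.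
- Against it here: enantioselection rests on a stoichiometric chiral base acting on a flexible macrocycle and on the geometry of C1=C15 in A2. The C2 carbinol must later be deleted from an allylic or propargylic position, where transposition or allene formation threatens. The Z-C11=C12 and E-C7=C8 alkenes still have to be made beforehand.
- Comparison: the chosen plan sets C1 by a catalytic step with an established facial model and keeps it remote from later chemistry. The alternative avoids organozinc chemoselectivity but needs about five operations after the ring is formed, against one.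

Alternative 2: The cut is the ring bond C9–C10. KN(SiMe3)2 would generate the sulfonyl-stabilised carbanion at C10 of the open-chain bromo sulfone A4, which would displace the primary allylic bromide at C9 and close the ring to the macrocyclic sulfone A3.
- In its favour: this is a classical, metal-free macrocyclisation that tolerates moderate dilution, all alkenes are preset, and either C10 epimer converges. For the ring closure itself it is at least the equal of the chosen Negishi closure and probably the more dependable.
- Against it here: reductive removal of an allylic sulfone can shift or isomerise the adjacent C11=C12 alkene, which is the Z alkene that is hardest to make. Competing SN2′ attack on the allylic bromide is possible. The carboxyl must be carried as a silyloxymethyl group and re-oxidised in two stages.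
- Comparison: after cyclisation about four steps remain (desulfonylation, desilylation, two oxidations), and A4 requires a long linear assembly with three stereodefined alkenes. The chosen plan never exposes the Z alkene to a step that can move it. On C1 the two plans are equal, since both need a separate asymmetric step.

Alternative 3: The cuts are C1–C14 and C1–C15. The carbamate A6 would be lithiated at C1 with s-BuLi and (+)-sparteine and trapped by the boronic ester A7, with 1,2-migration forming C1–C14. The alkenyllithium 3 and iodine would then effect a Zweifel olefination forming C1–C15, to give A5.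
- In its favour: the stereocentre is reagent-controlled and stereospecifically carried through, the union is modular, and it uses the same alkenyllithium 3. On the expected level of enantiocontrol at C1 it is the equal or the better of the rhodium step.
- Against it here: it needs a stoichiometric chiral diamine at low temperature. The Z alkene of A7 must still be made separately, for instance by the same carbocupration. A5 ends at an allylic oxygen on C10, so C9–C10 would have to be formed by an allylic sp3–sp3 coupling with SN2′ and Z-to-E risks. The ring closure is not addressed at all.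
- Comparison: the chosen plan forms the Z alkene and joins the two halves in the same step. The alternative adds a fragment coupling and several protecting-group steps before the same endgame, so its step economy is worse.

Key step: step 12

Remark on the chemistry: the C13–C14–C1–C2–C3 unit has C1 at its centre, so it is assembled from a four-carbon acetal alkene and an acrylate (a four-carbon diol would leave one methylene too many on the C13 arm). The C3 acetal is carried as the diethyl acetal and the C5 oxygen as a tert-butyldiphenylsilyl ether; the carbon skeletons of the key-step partners and product are unchanged. The (R)-BINAP ligand is assigned from the accepted facial model for (E)-enoates and is to be verified at the stage of 9.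

## Route

Step 1
Reactants: 1 6-methylhept-5-en-2-one (sulcatone)
Product: 2 (E)-N'-(6-methylhept-5-en-2-ylidene)-2,4,6-tri(propan-2-yl)benzenesulfonohydrazide
Conditions: TrisNHNH2, MeOH, rt
Reagents that add atoms: 2,4,6-tri(propan-2-yl)benzenesulfonohydrazide, CC(C)c1cc(C(C)C)c(S(=O)(=O)NN)c(C(C)C)c1
Why: Hydrazone condensation of a methyl ketone; the hindered arenesulfonyl group should favour the E hydrazone (sulfonamide nitrogen syn to the methyl group), which is the isomer needed for the next step.

Step 2
Reactants: 2 the trisylhydrazone
Product: 4 4,4,5,5-tetramethyl-2-(6-methylhepta-1,5-dien-2-yl)-1,3,2-dioxaborolane, via 6-methylhepta-1,5-dien-2-yllithium 3 (not isolated)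
Conditions: n-BuLi (2.1 equiv), TMEDA, hexane/THF, −78 to 0 °C; then iPrOBpin, −78 °C to rt
Reagents that add atoms: 2-isopropoxy-4,4,5,5-tetramethyl-1,3,2-dioxaborolane, CC(C)OB1OC(C)(C)C(C)(C)O1
Why: Shapiro reaction; the dianion forms by deprotonation of the methyl group syn to the sulfonamide and loses sulfinate and dinitrogen to give the 2-lithio-1-alkene, which is borylated at carbon.

Step 3
Reactants: 5 4,4-diethoxybut-1-ene; 6 tert-butyl prop-2-enoate
Product: 7 tert-butyl (2E)-5,5-diethoxypent-2-enoate
Conditions: second-generation Grubbs catalyst RuCl2(=CHPh)(H2IMes)(PCy3) (2.5 mol%), 6 (3 equiv), CH2Cl2, 40 °C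
Reagents that add atoms: none
Why: Olefin cross-metathesis of an unhindered terminal alkene with an acrylate, a pairing that should be selective for the cross product and for the E enoate; ethene is lost.

Step 4
Reactants: 7 the enoate; 4 the alkenylboronate
Product: 8 tert-butyl (3S)-3-(2,2-diethoxyethyl)-8-methyl-4-methylidenenon-7-enoate
Conditions: [RhCl(C2H4)2]2 (2.5 mol%), (R)-BINAP (6 mol%), 4 (1.5 equiv), aq. KOH (0.5 equiv), 1,4-dioxane, 50 °C
Reagents that add atoms: none
Why: Hayashi–Miyaura rhodium-catalysed asymmetric conjugate addition; the alkenylrhodium–BINAP species formed by transmetalation inserts the enoate on one face and the oxa-π-allylrhodium is protonated by water. With (R)-BINAP the accepted model (attack on the re face of the α-carbon of an (E)-enoate) should deliver C15 to the face that gives (3S)-8, which is C1 (R) of the target. The tert-butyl ester resists hydroxide and should raise the selectivity.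

Step 5
Reactants: 8 the tert-butyl ester
Product: 9 (3R)-3-(2,2-diethoxyethyl)-8-methyl-4-methylidenenon-7-en-1-ol
Conditions: LiAlH4, THF, 0 °C; H2O, aq. NaOH work-up
Reagents that add atoms: none
Why: Hydride reduction of the ester to the primary alcohol; the acetal and the alkenes are inert, and the basic work-up prevents the δ-hydroxy acetal from closing to a cyclic acetal.

Step 6
Reactants: 9 the alcohol
Product: 10 (7S)-7-(2-bromoethyl)-9,9-diethoxy-2-methyl-6-methylidenenon-2-ene
Conditions: CBr4, PPh3, 2,6-lutidine, CH2Cl2, 0 °C
Reagents that add atoms: tetrabromomethane, BrC(Br)(Br)Br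
Why: Appel bromination of a primary alcohol by SN2 displacement of the alkoxyphosphonium ion; the lutidine buffer protects the acetal, and C1 is not involved (its descriptor changes only because bromine alters the priorities).

Step 7
Reactants: 11 but-3-yn-1-ol
Product: 12 tert-butyl(but-3-yn-1-yloxy)dimethylsilane
Conditions: TBSCl, imidazole, CH2Cl2, rt
Reagents that add atoms: tert-butyl(chloro)dimethylsilane, CC(C)(C)[Si](C)(C)Cl
Why: Standard silylation; the silyl ether marks the C10 oxygen so that it can later be told apart from the C5 oxygen.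

Step 8
Reactants: 12 the silyl ether; 13 oxirane
Product: 16 (3E)-6-{[tert-butyl(dimethyl)silyl]oxy}-4-methylhex-3-en-1-ol, via (E)-alkenyl(dimethyl)alane 14 (not isolated), via lithium butyl(alkenyl)dimethylalanate 15 (not isolated)
Conditions: AlMe3 (2 equiv), Cp2ZrCl2 (0.2 equiv), CH2Cl2, 0 °C to rt; evaporate, hexane/THF; n-BuLi, −78 °C; oxirane, −78 °C to rt
Reagents that add atoms: trimethylaluminium, C[Al](C)C
Why: Zirconium-catalysed Negishi carboalumination adds methyl (to C8) and aluminium (to C7) syn across the terminal alkyne. The alanate formed with n-BuLi opens oxirane at the alkenyl carbon with retention, so C6 ends up trans to C9 (E).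

Step 9
Reactants: 16 the homoallylic alcohol
Product: 17 (E)-1-(tert-butyldiphenylsilyloxy)-6-(tert-butyldimethylsilyloxy)-4-methylhex-3-ene
Conditions: TBDPSCl, imidazole, CH2Cl2, rt
Reagents that add atoms: tert-butyl(chloro)diphenylsilane, CC(C)(C)[Si](Cl)(c1ccccc1)c1ccccc1
Why: Silylation of the primary C5 hydroxyl with the more acid-stable silyl group, which has to survive the later acetal hydrolysis.

Step 10
Reactants: 17 the bis-silyl ether
Product: 18 (3E)-6-{[tert-butyl(diphenyl)silyl]oxy}-3-methylhex-3-en-1-ol
Conditions: PPTS (0.2 equiv), EtOH, 40 °C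
Reagents that add atoms: none
Why: Mild acid-catalysed solvolysis removes a primary tert-butyldimethylsilyl ether much faster than a tert-butyldiphenylsilyl ether, freeing only the C10 hydroxyl.

Step 11
Reactants: 18 the alcohol
Product: 19 tert-butyl{[(3E)-6-iodo-4-methylhex-3-en-1-yl]oxy}diphenylsilane
Conditions: I2, PPh3, imidazole, CH2Cl2, 0 °C, dark
Reagents that add atoms: iodine, II
Why: Appel-type iodination of a primary alcohol under buffered conditions; the trisubstituted alkene and the silyl ether are unaffected.

Step 12
Reactants: 10 the bromide; 20 propyne; 19 the iodide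
Product: 24 tert-butyl{[(3E,7Z,11R)-11-(2,2-diethoxyethyl)-4,8,16-trimethyl-12-methylideneheptadeca-3,7,15-trien-1-yl]oxy}diphenylsilane, via Grignard reagent 21 (not isolated), via alkylcopper 22 (not isolated), via (Z)-alkenylcopper 23 (not isolated)
Conditions: Mg, Et2O, reflux; CuBr·SMe2 (1 equiv), Et2O/Me2S, −45 °C; propyne (excess), −25 °C; then 19 (0.8 equiv), P(OEt)3, DMPU, THF, −30 °C to rt
Reagents that add atoms: none
Why: Three-component carbocupration–alkylation of the Normant type. The Grignard reagent 21 and CuBr·SMe2 give the alkylcopper 22, which adds across propyne in a concerted syn manner, the alkyl group going to the methyl-bearing carbon (C12) and copper to the terminal carbon (C11), as the polarisation and sterics of a terminal alkyne dictate. The alkenylcopper 23 is configurationally stable at low temperature and is alkylated at C11 by the primary iodide 19 with retention once P(OEt)3 and DMPU are added, so C13 and C10 end up cis, which is the Z geometry. The closest known reaction type is the carbocupration of terminal alkynes by alkylcopper–magnesium halide reagents followed by alkylation of the alkenylcopper, a standard route to stereodefined trisubstituted alkenes. No ring is closed and no stereocentre is formed; C1 is two carbons from the metal-bearing carbon and is carried through unchanged. The step needs regioselectivity, syn stereospecificity and retentive alkylation; the first two are intrinsic to propyne carbocupration in ether and the third to the alkenyl–copper bond, and both carbon partners are unhindered primary centres. The acetal, the silyl ether and the isolated alkenes are inert to organocopper reagents, and the E alkene of 19 is not touched.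

Step 13
Reactants: 24 the acetal
Product: 25 (3R,6Z,10E)-13-{[tert-butyl(diphenyl)silyl]oxy}-6,10-dimethyl-3-(6-methylhepta-1,5-dien-2-yl)trideca-6,10-dienal
Conditions: PPTS (0.3 equiv), acetone/H2O (9:1), 50 °C
Reagents that add atoms: water, O
Why: Mild acid-catalysed acetal hydrolysis; the tert-butyldiphenylsilyl ether and the alkenes should tolerate these conditions, and C1 is β to the aldehyde and cannot epimerise.

Step 14
Reactants: 25 the aldehyde
Product: 26 tert-butyl{[(3E,7Z,11R)-4,8-dimethyl-11-(6-methylhepta-1,5-dien-2-yl)tetradeca-3,7-dien-13-yn-1-yl]oxy}diphenylsilane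
Conditions: Ohira–Bestmann reagent, K2CO3, MeOH, 0 °C to rt
Reagents that add atoms: dimethyl (1-diazo-2-oxopropyl)phosphonate, CC(=O)C(=[N+]=[N-])P(=O)(OC)OC
Why: Seyferth–Gilbert homologation in the Ohira–Bestmann form turns the C3 aldehyde into the C3≡C4 terminal alkyne under mild base; C4 comes from the diazo carbon.

Step 15
Reactants: 26 the terminal alkyne
Product: 28 methyl (5R,8Z,12E)-15-{[tert-butyl(diphenyl)silyl]oxy}-8,12-dimethyl-5-(6-methylhepta-1,5-dien-2-yl)pentadeca-8,12-dien-2-ynoate, via lithium acetylide 27 (not isolated)
Conditions: n-BuLi, THF, −78 °C; ClCO2Me, −78 to 0 °C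
Reagents that add atoms: methyl carbonochloridate, COC(=O)Cl
Why: Deprotonation of the terminal alkyne and C-acylation of the acetylide with a chloroformate; no other acidic or electrophilic site competes at −78 °C.

Step 16
Reactants: 28 the ynoate
Product: 30 methyl (2E,5R,8Z,12E)-15-{[tert-butyl(diphenyl)silyl]oxy}-2-iodo-8,12-dimethyl-5-(6-methylhepta-1,5-dien-2-yl)pentadeca-2,8,12-trienoate, via (E)-2-stannyl enoate 29 (not isolated)
Conditions: Pd(PPh3)4 (2 mol%), Bu3SnH (1.2 equiv, slow addition), THF, 0 °C; then I2, CH2Cl2, 0 °C, dark
Reagents that add atoms: iodine, II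
Why: Palladium-catalysed hydrostannation of an alkynoate adds hydrogen (to C3) and tin (to C4, α to the ester) syn, so C2 lies cis to the ester. Iododestannylation is an ipso substitution with retention and is far faster than any reaction of iodine with the isolated alkenes.

Step 17
Reactants: 30 the silyl ether
Product: 31 methyl (2E,5R,8Z,12E)-15-hydroxy-2-iodo-8,12-dimethyl-5-(6-methylhepta-1,5-dien-2-yl)pentadeca-2,8,12-trienoate
Conditions: HF·pyridine, pyridine, THF, 0 °C to rt
Reagents that add atoms: none
Why: Buffered fluoride cleavage of the primary silyl ether; these weakly acidic, non-nucleophilic conditions should leave the iodoenoate and the ester unchanged.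

Step 18
Reactants: 31 the alcohol
Product: 32 methyl (2E,5R,8Z,12E)-2,15-diiodo-8,12-dimethyl-5-(6-methylhepta-1,5-dien-2-yl)pentadeca-2,8,12-trienoate
Conditions: I2, PPh3, imidazole, CH2Cl2, 0 °C, dark
Reagents that add atoms: iodine, II
Why: Appel-type iodination of the primary C5 hydroxyl; exclusion of light and a thiosulfate quench guard the geometry of the iodoenoate.

Step 19
Reactants: 32 the diiodide
Product: 34 methyl (1Z,4R,7Z,11E)-7,11-dimethyl-4-(6-methylhepta-1,5-dien-2-yl)cyclotetradeca-1,7,11-triene-1-carboxylate, via alkylzinc iodide 33 (not isolated)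
Conditions: Zn dust (activated with BrCH2CH2Br and Me3SiCl), THF, 30 °C; then slow addition to Pd(PPh3)4 (10 mol%), THF, 50 °C, 0.002 M
Reagents that add atoms: none
Why: Zinc inserts into the primary alkyl C5–I bond much faster than into an alkenyl iodide in THF. The intramolecular Negishi coupling (oxidative addition of zerovalent palladium at C4–I, transmetalation, reductive elimination) forms C4–C5 with retention at C4, so the C3=C4 geometry of 32 is carried into the 14-membered ring. Slow addition keeps the organozinc dilute so that ring closure outruns oligomerisation.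

Step 20
Reactants: 34 the macrocyclic methyl ester
Product: 35 (1Z,4R,7Z,11E)-7,11-dimethyl-4-(6-methylhepta-1,5-dien-2-yl)cyclotetradeca-1,7,11-triene-1-carboxylic acid (target)
Conditions: LiOH, THF/MeOH/H2O, 40 °C; then cold 1 M HCl to pH 3
Reagents that add atoms: lithium hydroxide, [Li+].[OH-]
Why: Saponification of a conjugated methyl ester by acyl substitution; hydroxide at this temperature should neither isomerise nor deconjugate the trisubstituted enoate, and C1 is remote from the carboxyl group.

## Compound list

1 | 6-methylhept-5-en-2-one (sulcatone) | CC(=O)CCC=C(C)C | starting material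
2 | (E)-N'-(6-methylhept-5-en-2-ylidene)-2,4,6-tri(propan-2-yl)benzenesulfonohydrazide | C/C(CCC=C(C)C)=N\NS(=O)(=O)c1c(C(C)C)cc(C(C)C)cc1C(C)C | intermediate
3 | 6-methylhepta-1,5-dien-2-yllithium | [Li]C(=C)CCC=C(C)C | intermediate
4 | 4,4,5,5-tetramethyl-2-(6-methylhepta-1,5-dien-2-yl)-1,3,2-dioxaborolane | C=C(CCC=C(C)C)B1OC(C)(C)C(C)(C)O1 | intermediate
5 | 4,4-diethoxybut-1-ene | C=CCC(OCC)OCC | starting material
6 | tert-butyl prop-2-enoate | C=CC(=O)OC(C)(C)C | starting material
7 | tert-butyl (2E)-5,5-diethoxypent-2-enoate | CCOC(C/C=C/C(=O)OC(C)(C)C)OCC | intermediate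
8 | tert-butyl (3S)-3-(2,2-diethoxyethyl)-8-methyl-4-methylidenenon-7-enoate | C=C(CCC=C(C)C)[C@H](CC(=O)OC(C)(C)C)CC(OCC)OCC | intermediate
9 | (3R)-3-(2,2-diethoxyethyl)-8-methyl-4-methylidenenon-7-en-1-ol | C=C(CCC=C(C)C)[C@H](CCO)CC(OCC)OCC | intermediate
10 | (7S)-7-(2-bromoethyl)-9,9-diethoxy-2-methyl-6-methylidenenon-2-ene | C=C(CCC=C(C)C)[C@H](CCBr)CC(OCC)OCC | intermediate
11 | but-3-yn-1-ol | C#CCCO | starting material
12 | tert-butyl(but-3-yn-1-yloxy)dimethylsilane | C#CCCO[Si](C)(C)C(C)(C)C | intermediate
13 | oxirane | C1CO1 | starting material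
14 | [(1E)-4-{[tert-butyl(dimethyl)silyl]oxy}-2-methylbut-1-en-1-yl](dimethyl)alumane | C[Al](C)/C=C(\C)CCO[Si](C)(C)C(C)(C)C | intermediate
15 | lithium butyl[(1E)-4-{[tert-butyl(dimethyl)silyl]oxy}-2-methylbut-1-en-1-yl]dimethylaluminate | [Li+].CCCC[Al-](C)(C)/C=C(\C)CCO[Si](C)(C)C(C)(C)C | intermediate
16 | (3E)-6-{[tert-butyl(dimethyl)silyl]oxy}-4-methylhex-3-en-1-ol | OCC/C=C(\C)CCO[Si](C)(C)C(C)(C)C | intermediate
17 | (E)-1-(tert-butyldiphenylsilyloxy)-6-(tert-butyldimethylsilyloxy)-4-methylhex-3-ene | CC(C)(C)[Si](c1ccccc1)(c1ccccc1)OCC/C=C(\C)CCO[Si](C)(C)C(C)(C)C | intermediate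
18 | (3E)-6-{[tert-butyl(diphenyl)silyl]oxy}-3-methylhex-3-en-1-ol | OCC/C(C)=C/CCO[Si](c1ccccc1)(c1ccccc1)C(C)(C)C | intermediate
19 | tert-butyl{[(3E)-6-iodo-4-methylhex-3-en-1-yl]oxy}diphenylsilane | ICC/C(C)=C/CCO[Si](c1ccccc1)(c1ccccc1)C(C)(C)C | intermediate
20 | propyne | CC#C | starting material
21 | [(3S)-3-(2,2-diethoxyethyl)-8-methyl-4-methylidenenon-7-en-1-yl]magnesium bromide | C=C(CCC=C(C)C)[C@H](CC[Mg]Br)CC(OCC)OCC | intermediate
22 | [(3S)-3-(2,2-diethoxyethyl)-8-methyl-4-methylidenenon-7-en-1-yl]copper (as its MgBr2 and Me2S complex) | C=C(CCC=C(C)C)[C@H](CC[Cu])CC(OCC)OCC | intermediate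
23 | [(1Z,5R)-5-(2,2-diethoxyethyl)-2,10-dimethyl-6-methylideneundeca-1,9-dien-1-yl]copper | C=C(CCC=C(C)C)[C@H](CC/C(C)=C\[Cu])CC(OCC)OCC | intermediate
24 | tert-butyl{[(3E,7Z,11R)-11-(2,2-diethoxyethyl)-4,8,16-trimethyl-12-methylideneheptadeca-3,7,15-trien-1-yl]oxy}diphenylsilane | C=C(CCC=C(C)C)[C@H](CC/C(C)=C\CC/C(C)=C/CCO[Si](c1ccccc1)(c1ccccc1)C(C)(C)C)CC(OCC)OCC | intermediate
25 | (3R,6Z,10E)-13-{[tert-butyl(diphenyl)silyl]oxy}-6,10-dimethyl-3-(6-methylhepta-1,5-dien-2-yl)trideca-6,10-dienal | C=C(CCC=C(C)C)[C@H](CC/C(C)=C\CC/C(C)=C/CCO[Si](c1ccccc1)(c1ccccc1)C(C)(C)C)CC=O | intermediate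
26 | tert-butyl{[(3E,7Z,11R)-4,8-dimethyl-11-(6-methylhepta-1,5-dien-2-yl)tetradeca-3,7-dien-13-yn-1-yl]oxy}diphenylsilane | C=C(CCC=C(C)C)[C@H](CC/C(C)=C\CC/C(C)=C/CCO[Si](c1ccccc1)(c1ccccc1)C(C)(C)C)CC#C | intermediate
27 | lithium acetylide of 26 (lithium on the terminal alkyne carbon C4) | C=C(CCC=C(C)C)[C@H](CC/C(C)=C\CC/C(C)=C/CCO[Si](c1ccccc1)(c1ccccc1)C(C)(C)C)CC#C[Li] | intermediate
28 | methyl (5R,8Z,12E)-15-{[tert-butyl(diphenyl)silyl]oxy}-8,12-dimethyl-5-(6-methylhepta-1,5-dien-2-yl)pentadeca-8,12-dien-2-ynoate | C=C(CCC=C(C)C)[C@H](CC/C(C)=C\CC/C(C)=C/CCO[Si](c1ccccc1)(c1ccccc1)C(C)(C)C)CC#CC(=O)OC | intermediate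
29 | methyl (2E,5R,8Z,12E)-15-{[tert-butyl(diphenyl)silyl]oxy}-8,12-dimethyl-5-(6-methylhepta-1,5-dien-2-yl)-2-(tributylstannyl)pentadeca-2,8,12-trienoate | C=C(CCC=C(C)C)[C@H](CC/C(C)=C\CC/C(C)=C/CCO[Si](c1ccccc1)(c1ccccc1)C(C)(C)C)C/C=C(\C(=O)OC)[Sn](CCCC)(CCCC)CCCC | intermediate
30 | methyl (2E,5R,8Z,12E)-15-{[tert-butyl(diphenyl)silyl]oxy}-2-iodo-8,12-dimethyl-5-(6-methylhepta-1,5-dien-2-yl)pentadeca-2,8,12-trienoate | C=C(CCC=C(C)C)[C@H](CC/C(C)=C\CC/C(C)=C/CCO[Si](c1ccccc1)(c1ccccc1)C(C)(C)C)C/C=C(\C(=O)OC)I | intermediate
31 | methyl (2E,5R,8Z,12E)-15-hydroxy-2-iodo-8,12-dimethyl-5-(6-methylhepta-1,5-dien-2-yl)pentadeca-2,8,12-trienoate | C=C(CCC=C(C)C)[C@H](CC/C(C)=C\CC/C(C)=C/CCO)C/C=C(\C(=O)OC)I | intermediate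
32 | methyl (2E,5R,8Z,12E)-2,15-diiodo-8,12-dimethyl-5-(6-methylhepta-1,5-dien-2-yl)pentadeca-2,8,12-trienoate | C=C(CCC=C(C)C)[C@H](CC/C(C)=C\CC/C(C)=C/CCI)C/C=C(\C(=O)OC)I | intermediate
33 | alkylzinc iodide of 32 (iodozinc on C15 of the pentadecatrienoate chain, ring atom C5) | C=C(CCC=C(C)C)[C@H](CC/C(C)=C\CC/C(C)=C/CC[Zn]I)C/C=C(\C(=O)OC)I | intermediate
34 | methyl (1Z,4R,7Z,11E)-7,11-dimethyl-4-(6-methylhepta-1,5-dien-2-yl)cyclotetradeca-1,7,11-triene-1-carboxylate | C=C(CCC=C(C)C)[C@H]1C/C=C(\C(=O)OC)CC/C=C(\C)CC/C=C(/C)CC1 | intermediate
35 | (1Z,4R,7Z,11E)-7,11-dimethyl-4-(6-methylhepta-1,5-dien-2-yl)cyclotetradeca-1,7,11-triene-1-carboxylic acid | C=C(CCC=C(C)C)[C@H]1C/C=C(\C(=O)O)CC/C=C(\C)CC/C=C(/C)CC1 | target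

## Step count and risks

Total: 20 steps. Longest linear sequence: 14 steps (steps 1, 2, 4, 5, 6 and 12 to 20; the arm from 11 through steps 7 to 11 is equally long).

Least certain steps:

Step 12 (key step). The carbocupration itself is dependable, but the alkylation of the alkenylcopper by an unactivated primary iodide can be slow. The alkenylcopper may then decompose or dimerise on warming, or the homoallylic iodide may undergo dehydrohalogenation towards the conjugated diene. Either would lower the conversion without affecting the Z geometry. Fallback (sets out from 10, returns at 24): 10 is taken to the alkenylcopper 23 as before, but 23 is quenched with iodine to give, with retention, (1Z,5R)-5-(2,2-diethoxyethyl)-1-iodo-2,10-dimethyl-6-methylideneundeca-1,9-diene F1. Separately 19 is treated with activated zinc in THF to give the homoallylic alkylzinc iodide F2. F1 and F2 are then joined by a Negishi coupling with PdCl2(dppf) in THF at 40 °C, which should give 24 with the same Z alkene.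

Step 19. Zinc may also insert into the activated alkenyl C4–I bond (loss of chemoselectivity), the organozinc may be protonated before it cyclises, intermolecular coupling may compete if the stationary concentration is too high, and the iodoenoate may isomerise. Fallback (sets out from 24, returns at 34): Bu4NF removes the silyl group of 24 to give the C5 alcohol F3, and I2/PPh3/imidazole gives the C5 iodide F4. The sodium salt of commercial methyl bis(2,2,2-trifluoroethyl)phosphonoacetate (NaH, DMF) is alkylated by F4 to the α-alkylated phosphonate F5, and PPTS in wet acetone unmasks the phosphonate aldehyde F6. KN(SiMe3)2 with 18-crown-6 in THF at −78 °C under high dilution then closes the ring by an intramolecular olefination of the Still–Gennari type to 34. The selectivity of that closure for C2 cis to the ester would have to be checked and the minor isomer removed.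

Step 4. Transmetalation of the hindered 1-substituted alkenylboronate may be slow, so that protodeboronation competes, and facial selectivity on an acyclic enoate may be moderate. Fallback (sets out from 5 and 3, returns at 9): (4R)-4-phenyl-1,3-oxazolidin-2-one is N-acylated with acryloyl chloride to (4R)-4-phenyl-3-(prop-2-enoyl)-1,3-oxazolidin-2-one F7, and cross-metathesis of F7 with 5 gives the (E)-enoyl imide F8. The alkenyllithium 3 is transmetalated with MgBr2·OEt2 to (6-methylhepta-1,5-dien-2-yl)magnesium bromide F9. With CuBr·SMe2 in THF at −40 °C, F9 should add to the chelated s-cis conformer of F8 from the face opposite the phenyl group to give the (3S)-adduct F10. LiBH4 in wet ether then releases 9 and the auxiliary.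

Step 16. Hydrostannation may place part of the tin at C3 (incomplete regiocontrol), and light or excess iodine may isomerise the less stable iodoenoate geometry during iododestannylation. Fallback (sets out from 25, returns at 34): commercial methyl bis(2,2,2-trifluoroethyl)phosphonoacetate is α-brominated to methyl 2-[bis(2,2,2-trifluoroethoxy)phosphoryl]-2-bromoacetate F11. Olefination of 25 with F11 (t-BuOK, 18-crown-6, THF, −78 °C), a reaction known to favour the isomer with the β-substituent cis to the ester, gives the (E)-2-bromoenoate silyl ether F12. HF·pyridine gives the bromoenoate alcohol F13, and I2/PPh3/imidazole gives the bromo iodide F14. Zinc insertion at the alkyl iodide (an alkenyl bromide is inert to zinc dust) gives the alkylzinc iodide F15, which is closed with Pd(PPh3)4 under the conditions of step 19 to 34.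

## Further compounds

F1 | step 12 | (1Z,5R)-5-(2,2-diethoxyethyl)-1-iodo-2,10-dimethyl-6-methylideneundeca-1,9-diene | C=C(CCC=C(C)C)[C@H](CC/C(C)=C\I)CC(OCC)OCC
F2 | step 12 | [(3E)-6-{[tert-butyl(diphenyl)silyl]oxy}-3-methylhex-3-en-1-yl]zinc iodide | I[Zn]CC/C(C)=C/CCO[Si](c1ccccc1)(c1ccccc1)C(C)(C)C
F3 | step 19 | (3E,7Z,11R)-11-(2,2-diethoxyethyl)-4,8,16-trimethyl-12-methylideneheptadeca-3,7,15-trien-1-ol | C=C(CCC=C(C)C)[C@H](CC/C(C)=C\CC/C(C)=C/CCO)CC(OCC)OCC
F4 | step 19 | (3E,7Z,11R)-11-(2,2-diethoxyethyl)-1-iodo-4,8,16-trimethyl-12-methylideneheptadeca-3,7,15-triene | C=C(CCC=C(C)C)[C@H](CC/C(C)=C\CC/C(C)=C/CCI)CC(OCC)OCC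
F5 | step 19 | methyl (5E,9Z,13R)-2-[bis(2,2,2-trifluoroethoxy)phosphoryl]-13-(2,2-diethoxyethyl)-6,10,18-trimethyl-14-methylidenenonadeca-5,9,17-trienoate (both C2 epimers) | C=C(CCC=C(C)C)[C@H](CC/C(C)=C\CC/C(C)=C/CCC(C(=O)OC)P(=O)(OCC(F)(F)F)OCC(F)(F)F)CC(OCC)OCC
F6 | step 19 | methyl (5E,9Z,13R)-2-[bis(2,2,2-trifluoroethoxy)phosphoryl]-6,10,18-trimethyl-14-methylidene-13-(2-oxoethyl)nonadeca-5,9,17-trienoate (both C2 epimers) | C=C(CCC=C(C)C)[C@H](CC/C(C)=C\CC/C(C)=C/CCC(C(=O)OC)P(=O)(OCC(F)(F)F)OCC(F)(F)F)CC=O
F7 | step 4 | (4R)-4-phenyl-3-(prop-2-enoyl)-1,3-oxazolidin-2-one | C=CC(=O)N1[C@H](c2ccccc2)COC1=O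
F8 | step 4 | (4R)-3-[(2E)-5,5-diethoxypent-2-enoyl]-4-phenyl-1,3-oxazolidin-2-one | CCOC(C/C=C/C(=O)N1[C@H](c2ccccc2)COC1=O)OCC
F9 | step 4 | (6-methylhepta-1,5-dien-2-yl)magnesium bromide | C=C([Mg]Br)CCC=C(C)C
F10 | step 4 | (4R)-3-[(3S)-3-(2,2-diethoxyethyl)-8-methyl-4-methylidenenon-7-enoyl]-4-phenyl-1,3-oxazolidin-2-one | C=C(CCC=C(C)C)[C@H](CC(=O)N1[C@H](c2ccccc2)COC1=O)CC(OCC)OCC
F11 | step 16 | methyl 2-[bis(2,2,2-trifluoroethoxy)phosphoryl]-2-bromoacetate | COC(=O)C(Br)P(=O)(OCC(F)(F)F)OCC(F)(F)F
F12 | step 16 | methyl (2E,5R,8Z,12E)-2-bromo-15-{[tert-butyl(diphenyl)silyl]oxy}-8,12-dimethyl-5-(6-methylhepta-1,5-dien-2-yl)pentadeca-2,8,12-trienoate | C=C(CCC=C(C)C)[C@H](CC/C(C)=C\CC/C(C)=C/CCO[Si](c1ccccc1)(c1ccccc1)C(C)(C)C)C/C=C(\C(=O)OC)Br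
F13 | step 16 | methyl (2E,5R,8Z,12E)-2-bromo-15-hydroxy-8,12-dimethyl-5-(6-methylhepta-1,5-dien-2-yl)pentadeca-2,8,12-trienoate | C=C(CCC=C(C)C)[C@H](CC/C(C)=C\CC/C(C)=C/CCO)C/C=C(\C(=O)OC)Br
F14 | step 16 | methyl (2E,5R,8Z,12E)-2-bromo-15-iodo-8,12-dimethyl-5-(6-methylhepta-1,5-dien-2-yl)pentadeca-2,8,12-trienoate | C=C(CCC=C(C)C)[C@H](CC/C(C)=C\CC/C(C)=C/CCI)C/C=C(\C(=O)OC)Br
F15 | step 16 | alkylzinc iodide of F14 (iodozinc on C15 of the chain) | C=C(CCC=C(C)C)[C@H](CC/C(C)=C\CC/C(C)=C/CC[Zn]I)C/C=C(\C(=O)OC)Br
A1 | alternative 1 | (1R,6E,10Z,14S)-7,11-dimethyl-14-(6-methylhepta-1,5-dien-2-yl)cyclotetradeca-6,10-dien-2-yn-1-ol (1S,2R in the target numbering) | C=C(CCC=C(C)C)[C@H]1[C@@H](O)C#CCC/C=C(\C)CC/C=C(/C)CC1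
A2 | alternative 1 | 17-membered cyclic propargylic allylic ether C2–O–CH2–C15(=C1), side chain on C15, one C1=C15 geometry drawn | O1CC#CCC/C=C(\C)CC/C=C(/C)CC/C=C(\CCC=C(C)C)C1
A3 | alternative 2 | 14-membered C10 phenyl sulfone with a tert-butyldimethylsilyloxymethyl group on C4 (either C10 epimer) | C=C(CCC=C(C)C)[C@H]1C/C=C(\CO[Si](C)(C)C(C)(C)C)CC/C=C(\C)CC(S(=O)(=O)c2ccccc2)/C=C(/C)CC1
A4 | alternative 2 | open-chain precursor with a primary allylic bromide at C9 and an allylic phenyl sulfone at C10 | C=C(CCC=C(C)C)[C@H](CC/C(C)=C\CS(=O)(=O)c1ccccc1)C/C=C(\CO[Si](C)(C)C(C)(C)C)CC/C=C(\C)CBr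
A5 | alternative 3 | C3–C10 fragment with C1, the side chain and the Z-C11=C12 alkene, silyl ethers at C3 and C10 | C=C(CCC=C(C)C)[C@H](CC/C(C)=C\CO[Si](c1ccccc1)(c1ccccc1)C(C)(C)C)CCO[Si](C)(C)C(C)(C)C
A6 | alternative 3 | 3-{[tert-butyl(dimethyl)silyl]oxy}propyl N,N-di(propan-2-yl)carbamate | CC(C)N(C(C)C)C(=O)OCCCO[Si](C)(C)C(C)(C)C
A7 | alternative 3 | tert-butyl{[(2Z)-3-methyl-5-(4,4,5,5-tetramethyl-1,3,2-dioxaborolan-2-yl)pent-2-en-1-yl]oxy}diphenylsilane | CC1(C)OB(CC/C(C)=C\CO[Si](c2ccccc2)(c2ccccc2)C(C)(C)C)OC1(C)C
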